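**Strategy**

Numbering as a benzo[7]annulene. The seven-membered ring (C4a, C5–C9, C9a) is drawn from the six-membered enedione ring of a catalytic asymmetric quinone Diels–Alder adduct, which fixes the cis ring fusion. The key step exploits the quaternary gem-dimethyl carbon C9 that sits between ring-fusion C9a and oxygenated C8: a Krief seleno-pinacol ring expansion pushes C9a from the C8 carbinol carbon onto an exocyclic CMe2 cation, so that the ring grows by one atom, the quaternary centre forms and C8 becomes a ketone in one operation, with retention at C9a. Its precursor is the β-hydroxy selenide from 2-lithio-2-(methylselanyl)propane and the adduct.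

Key step: step 5

Remark (assumption): the sense of induction of the BINOL–Ti catalyst in step 2 is assigned by analogy; the antipodal ligand is used if it proves opposite.
Remark (assumption): in step 6 the CBS catalyst is taken to treat the quaternary C9 side of the ketone as the large group.

**Route**

Step 1
Reactants: 1 3-methylbut-3-en-2-one
Product: 2 3-methyl-2-[(triisopropylsilyl)oxy]buta-1,3-diene
Conditions: TIPSOTf, Et3N, CH2Cl2, 0 °C → rt
Reagents that add atoms: triisopropylsilyl triflate, CC(C)[Si](OS(=O)(=O)C(F)(F)F)(C(C)C)C(C)C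
Why: Silyl enol ether formation by soft enolisation toward the only enolisable (methyl) side should give the 2-silyloxy diene.

Step 2
Reactants: 2 3-methyl-2-[(triisopropylsilyl)oxy]buta-1,3-diene; 3 2-methoxy-1,4-benzoquinone
Product: 4 (4aR,8aS)-2-methoxy-7-methyl-6-[(triisopropylsilyl)oxy]-4a,5,8,8a-tetrahydronaphthalene-1,4-dione (cis-fused)
Conditions: (S)-BINOL/TiCl2(Oi-Pr)2 (Mikami catalyst, 15 mol %), 4 Å MS, toluene/CH2Cl2, −60 → −20 °C
Reagents that add atoms: none
Why: Catalytic asymmetric quinone Diels–Alder reaction: Ti is chelated by C1=O and the methoxy oxygen, only the unsubstituted C5=C6 bond reacts, the nucleophilic CH2 terminus next to C–OSi bonds to C5 (β to the activated carbonyl), suprafacial addition gives the cis fusion and the ligand selects the quinone face that sets 4aR,8aS.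

Step 3
Reactants: 5 acetone; 6 dimethyl diselenide
Product: 8 2,2-bis(methylselanyl)propane, via methaneselenol 7 (not isolated)
Conditions: H3PO2 (50 % aq.), THF, 60 °C; then acetone, ZnCl2, CH2Cl2, 0 °C → rt
Reagents that add atoms: none
Why: Reduction of the diselenide to the selenol followed by Lewis-acid selenoacetalisation of the ketone is the standard entry to this reagent precursor.

Step 4
Reactants: 4 the Diels–Alder adduct; 8 2,2-bis(methylselanyl)propane
Product: 10 (4aR,8aS)-1-hydroxy-2-methoxy-7-methyl-1-[2-(methylselanyl)propan-2-yl]-6-[(triisopropylsilyl)oxy]-4a,5,8,8a-tetrahydronaphthalen-4(1H)-one (numbering of 4 kept; C1 configuration undefined and lost in step 5), via 2-lithio-2-(methylselanyl)propane 9 (not isolated)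
Conditions: 8, n-BuLi, THF, −78 °C; then 4 added at −78 °C; NH4Cl (aq.)
Reagents that add atoms: none
Why: Se/Li exchange gives a weakly basic, strongly nucleophilic α-selenoalkyllithium that should add 1,2 to the cross-conjugated C1 ketone, which is more electrophilic than the vinylogous ester carbonyl C4, faster than it enolises the adduct.

Step 5
Reactants: 10 the β-hydroxy selenide
Product: 11 (4aR,9aS)-7-methoxy-2,9,9-trimethyl-3-[(triisopropylsilyl)oxy]-1,4,4a,9a-tetrahydro-5H-benzo[7]annulene-5,8(9H)-dione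
Conditions: AgBF4 on neutral Al2O3, CH2Cl2, 0 °C → rt
Reagents that add atoms: none
Why: Ag(I) binds selenium and turns MeSe into a leaving group on the tertiary carbon; as the C–Se bond ionises, the ring bond C1–C8a (numbering of 10) shifts to the developing cation and the carbinol oxygen closes to the ketone, a seleno-pinacol (Krief) one-carbon ring expansion of the type that converts cyclohexanones into 2,2-dimethylcycloheptanones. The seven-membered ring therefore arises by a 1,2-shift that enlarges the six-membered enedione ring by one atom, not by a cyclisation, and the new quaternary carbon C9 ends up between C8=O and C9a. No new stereocentre is formed; the migrating ring-fusion carbon keeps its configuration (suprafacial shift with retention), so the cis fusion of step 2 is carried into the bicyclo[5.4.0] skeleton. The selectivity needed is migration of the sp3 ring-fusion carbon rather than the alkenyl carbon C2: C2 is the β-carbon of the vinylogous ester C2=C3–C4=O, so its migration would place positive charge on C3 next to the carbonyl, whereas the more substituted sp3 carbon is the normal migrating group in this rearrangement. Alumina buffers the HBF4 released, which should protect the silyl enol ether, and the inserted quaternary carbon removes the aromatisation pathway open to 4 and 10.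

Step 6
Reactants: 11 the ring-expanded dione
Product: 12 (4aR,8R,9aS)-8-hydroxy-7-methoxy-2,9,9-trimethyl-3-[(triisopropylsilyl)oxy]-1,4,4a,8,9,9a-hexahydro-5H-benzo[7]annulen-5-one
Conditions: (R)-2-methyl-CBS-oxazaborolidine (20 mol %), catecholborane, toluene/CH2Cl2, −78 °C
Reagents that add atoms: none
Why: Corey–Bakshi–Shibata reduction under reagent control: with the quaternary C9 side as the large group the catalyst-bound borane should deliver hydride to give 8R, while the vinylogous ester carbonyl and both enol ethers are inert to catecholborane at −78 °C.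

Step 7
Reactants: 12 the C8 alcohol
Product: 13 (4aR,8R,9aS)-8-hydroxy-2,5,9,9-tetramethyl-3-[(triisopropylsilyl)oxy]-1,4,4a,8,9,9a-hexahydro-7H-benzo[7]annulen-7-one
Conditions: MeLi (3 equiv), CeCl3, THF, −78 °C; then 0.5 M HCl, THF, 0 °C
Reagents that add atoms: methyllithium, [Li]C; water, O
Why: Stork–Danheiser sequence: the organocerium adds 1,2 to the vinylogous ester carbonyl C5, and acid-induced loss of the tertiary hydroxyl with hydrolysis of the methyl enol ether transposes the enone to C7=O/C5=C6, leaving C8 and the bulky silyl enol ether untouched.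

Step 8
Reactants: 13 the α'-hydroxy enone
Product: 14 (4aR,7R,8R,9aS)-2,5,9,9-tetramethyl-3-[(triisopropylsilyl)oxy]-4,4a,7,8,9,9a-hexahydro-1H-benzo[7]annulene-7,8-diol (trans-diol)
Conditions: Me4NBH(OAc)3, MeCN/AcOH (1:1), −30 → 0 °C
Reagents that add atoms: none
Why: Evans–Saksena hydroxyl-directed reduction: the C8 alkoxy(acetoxy)borohydride delivers hydride intramolecularly to the same face of the C7 ketone, which should give the trans (anti) diol and thus 7R.

Step 9
Reactants: 14 the trans-diol; 15 angelic acid [(Z)-2-methylbut-2-enoic acid]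
Product: 17 7-O-angelate of 14 [(4aR,7R,8R,9aS)-8-hydroxy-2,5,9,9-tetramethyl-3-[(triisopropylsilyl)oxy]-4,4a,7,8,9,9a-hexahydro-1H-benzo[7]annulen-7-yl (Z)-2-methylbut-2-enoate], via angelic 2,4,6-trichlorobenzoic anhydride 16 (not isolated)
Conditions: 15, 2,4,6-trichlorobenzoyl chloride, Et3N, toluene, rt; then 14, DMAP (cat.), 0 °C → rt
Reagents that add atoms: none
Why: Yamaguchi esterification transfers the angeloyl group without Z→E isomerisation and should select the allylic C7 hydroxyl over the neopentyl C8 hydroxyl on steric grounds.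

Step 10
Reactants: 15 angelic acid
Product: 18 (Z)-2-methylbut-2-en-1-ol
Conditions: LiAlH4, Et2O, 0 °C
Reagents that add atoms: none
Why: Hydride reduction of the acid to the allylic alcohol leaves the alkene geometry untouched.

Step 11
Reactants: 18 (Z)-2-methylbut-2-en-1-ol
Product: 19 [(2S,3R)-2,3-dimethyloxiran-2-yl]methanol
Conditions: Ti(Oi-Pr)4 (10 mol %), L-(+)-diisopropyl tartrate (12 mol %), t-BuOOH, 4 Å MS, CH2Cl2, −20 °C
Reagents that add atoms: tert-butyl hydroperoxide, CC(C)(C)OO
Why: Sharpless asymmetric epoxidation: the L-(+)-tartrate complex delivers oxygen to the alkene face that gives the (2S,3R)-epoxy alcohol, and the Z geometry fixes the trans relation of the two methyl groups.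

Step 12
Reactants: 19 the epoxy alcohol
Product: 20 (2R,3R)-2,3-dimethyloxirane-2-carboxylic acid
Conditions: RuCl3·xH2O (cat.), NaIO4, CCl4/MeCN/H2O, rt
Reagents that add atoms: sodium periodate, [Na+].[O-]I(=O)(=O)=O
Why: RuO4 oxidation of the primary alcohol to the acid; the quaternary α-carbon cannot epimerise and only its CIP descriptor changes (2S → 2R).

Step 13
Reactants: 17 the 7-O-angelate; 20 (2R,3R)-2,3-dimethyloxirane-2-carboxylic acid
Product: 22 (4aR,7R,8R,9aS)-7-[(Z)-2-methylbut-2-enoyloxy]-2,5,9,9-tetramethyl-3-[(triisopropylsilyl)oxy]-4,4a,7,8,9,9a-hexahydro-1H-benzo[7]annulen-8-yl (2R,3R)-2,3-dimethyloxirane-2-carboxylate, via mixed 2-methyl-6-nitrobenzoic anhydride 21 (not isolated)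
Conditions: 2-methyl-6-nitrobenzoic anhydride (MNBA), Et3N, DMAP (0.2 equiv), CH2Cl2, rt
Reagents that add atoms: none
Why: Shiina esterification acylates hindered secondary alcohols under mild basic conditions that should preserve the epoxide and the (Z)-angelate.

Step 14
Reactants: 22 the diester silyl enol ether
Product: 23 target CNP0315120.1, (4aR,7R,8R,9aS)-7-[(Z)-2-methylbut-2-enoyloxy]-2,5,9,9-tetramethyl-3-oxo-4,4a,7,8,9,9a-hexahydro-3H-benzo[7]annulen-8-yl (2R,3R)-2,3-dimethyloxirane-2-carboxylate
Conditions: Pd(OAc)2 (1.1 equiv), MeCN, rt → 40 °C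
Reagents that add atoms: none
Why: Saegusa–Ito oxidation: Pd(II) forms the C2 palladium enolate from the silyl enol ether and β-hydride elimination toward C1 gives the endocyclic 2-methyl enone without touching the esters, the epoxide or C9a.

**Compound list**

1 | 3-methylbut-3-en-2-one | CC(=O)C(C)=C | starting material
2 | 3-methyl-2-[(triisopropylsilyl)oxy]buta-1,3-diene | C=C(O[Si](C(C)C)(C(C)C)C(C)C)C(C)=C | intermediate
3 | 2-methoxy-1,4-benzoquinone | COC1=CC(=O)C=CC1=O | starting material
4 | (4aR,8aS)-2-methoxy-7-methyl-6-[(triisopropylsilyl)oxy]-4a,5,8,8a-tetrahydronaphthalene-1,4-dione | COC1=CC(=O)[C@@H]2CC(O[Si](C(C)C)(C(C)C)C(C)C)=C(C)C[C@@H]2C1=O | intermediate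
5 | acetone | CC(C)=O | starting material
6 | dimethyl diselenide | C[Se][Se]C | starting material
7 | methaneselenol | C[SeH] | intermediate
8 | 2,2-bis(methylselanyl)propane | CC(C)([Se]C)[Se]C | intermediate
9 | 2-lithio-2-(methylselanyl)propane | [Li]C(C)(C)[Se]C | intermediate
10 | (4aR,8aS)-1-hydroxy-2-methoxy-7-methyl-1-[2-(methylselanyl)propan-2-yl]-6-[(triisopropylsilyl)oxy]-4a,5,8,8a-tetrahydronaphthalen-4(1H)-one (C1 undefined) | COC1=CC(=O)[C@@H]2CC(O[Si](C(C)C)(C(C)C)C(C)C)=C(C)C[C@@H]2C1(O)C(C)(C)[Se]C | intermediate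
11 | (4aR,9aS)-7-methoxy-2,9,9-trimethyl-3-[(triisopropylsilyl)oxy]-1,4,4a,9a-tetrahydro-5H-benzo[7]annulene-5,8(9H)-dione | COC1=CC(=O)[C@@H]2CC(O[Si](C(C)C)(C(C)C)C(C)C)=C(C)C[C@@H]2C(C)(C)C1=O | intermediate
12 | (4aR,8R,9aS)-8-hydroxy-7-methoxy-2,9,9-trimethyl-3-[(triisopropylsilyl)oxy]-1,4,4a,8,9,9a-hexahydro-5H-benzo[7]annulen-5-one | COC1=CC(=O)[C@@H]2CC(O[Si](C(C)C)(C(C)C)C(C)C)=C(C)C[C@@H]2C(C)(C)[C@H]1O | intermediate
13 | (4aR,8R,9aS)-8-hydroxy-2,5,9,9-tetramethyl-3-[(triisopropylsilyl)oxy]-1,4,4a,8,9,9a-hexahydro-7H-benzo[7]annulen-7-one | O=C1C=C(C)[C@@H]2CC(O[Si](C(C)C)(C(C)C)C(C)C)=C(C)C[C@@H]2C(C)(C)[C@H]1O | intermediate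
14 | (4aR,7R,8R,9aS)-2,5,9,9-tetramethyl-3-[(triisopropylsilyl)oxy]-4,4a,7,8,9,9a-hexahydro-1H-benzo[7]annulene-7,8-diol | O[C@@H]1C=C(C)[C@@H]2CC(O[Si](C(C)C)(C(C)C)C(C)C)=C(C)C[C@@H]2C(C)(C)[C@H]1O | intermediate
15 | angelic acid, (Z)-2-methylbut-2-enoic acid | C/C=C(/C)C(=O)O | starting material
16 | angelic 2,4,6-trichlorobenzoic anhydride | C/C=C(/C)C(=O)OC(=O)c1c(Cl)cc(Cl)cc1Cl | intermediate
17 | 7-O-angelate of 14 | C/C=C(/C)C(=O)O[C@@H]1C=C(C)[C@@H]2CC(O[Si](C(C)C)(C(C)C)C(C)C)=C(C)C[C@@H]2C(C)(C)[C@H]1O | intermediate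
18 | (Z)-2-methylbut-2-en-1-ol | C/C=C(/C)CO | intermediate
19 | [(2S,3R)-2,3-dimethyloxiran-2-yl]methanol | OC[C@]1(C)O[C@@H]1C | intermediate
20 | (2R,3R)-2,3-dimethyloxirane-2-carboxylic acid | OC(=O)[C@]1(C)O[C@@H]1C | intermediate
21 | (2R,3R)-2,3-dimethyloxirane-2-carboxylic 2-methyl-6-nitrobenzoic anhydride | Cc1cccc([N+](=O)[O-])c1C(=O)OC(=O)[C@]1(C)O[C@@H]1C | intermediate
22 | 7-O-angelate 8-O-[(2R,3R)-2,3-dimethyloxirane-2-carboxylate] of 14 | C/C=C(/C)C(=O)O[C@@H]1C=C(C)[C@@H]2CC(O[Si](C(C)C)(C(C)C)C(C)C)=C(C)C[C@@H]2C(C)(C)[C@H]1OC(=O)[C@]1(C)O[C@@H]1C | intermediate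
23 | CNP0315120.1 | C/C=C(/C)C(=O)O[C@@H]1C=C(C)[C@@H]2CC(=O)C(C)=C[C@@H]2C(C)(C)[C@H]1OC(=O)[C@]1(C)O[C@@H]1C | target

**Step count**

Total steps: 14. Longest linear sequence: 10 steps (steps 1, 2, 4, 5, 6, 7, 8, 9, 13, 14).

**Steps most likely to fail**

Step 5. The rearrangement may take a different course: the methoxy-bearing alkenyl carbon could migrate instead of the ring-fusion carbon, the alkoxide could close to an oxirane instead of triggering the shift, or the silyl enol ether could be ionised by Ag(I)/HBF4. The fallback sets out from 4 and comes back at 11. Isopropenylmagnesium bromide/CeCl3 (THF, −78 °C) should add to C1=O of 4 to give the tertiary allylic alcohol (4aR,8aS)-1-hydroxy-1-isopropenyl-2-methoxy-7-methyl-6-[(triisopropylsilyl)oxy]-4a,5,8,8a-tetrahydronaphthalen-4(1H)-one F1. A cobalt-salen-catalysed hydrogen-atom-transfer radical–polar crossover (Co(salen) catalyst, N-fluoro-2,4,6-trimethylpyridinium triflate, PhSiH3, acetone, rt) would then generate the same exocyclic tertiary cation from the 1,1-disubstituted alkene without a Brønsted acid, and the semipinacol shift would give 11.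

Step 6. Reagent and substrate facial preferences at C8 may oppose each other, or the catalyst may not distinguish the quaternary side from the alkoxy-alkenyl side, leading to poor diastereoselectivity. The fallback sets out from 11 and comes back at 13, replacing hydride control by electrophilic oxygenation. NaBH4/CeCl3 (MeOH, −40 °C) reduces C8=O without regard to configuration, shown as the (4aR,8S,9aS) alcohol F2. The conditions of step 7 then give the C8-epimeric hydroxy enone F3. SmI2 (THF/MeOH, −78 °C) removes the α'-hydroxyl to give (4aR,9aS)-2,5,9,9-tetramethyl-3-[(triisopropylsilyl)oxy]-1,4,4a,8,9,9a-hexahydro-7H-benzo[7]annulen-7-one F4. KHMDS (THF, −78 °C) then 2-(phenylsulfonyl)-3-phenyloxaziridine should hydroxylate the C8 enolate on the face away from the ring-A carbon on C9a and return 13.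

Step 13. Acylation of the neopentyl C8 hydroxyl by an α,α-disubstituted acid may be sluggish, and under forcing basic conditions the neighbouring angelate may migrate from O7 to O8 or isomerise. The fallback sets out from 14 and comes back at 22, reversing the order of acylation. TESCl/imidazole (DMF, −20 °C) should silylate the less hindered C7 hydroxyl to give the 7-O-triethylsilyl ether F5. MNBA/DMAP esterification with 20 at 40 °C, now without a migrating acyl group, gives the 8-O-epoxy ester F6. HF·pyridine/pyridine (THF, 0 °C) removes the TES group to give the 7-hydroxy 8-ester F7, and the Yamaguchi conditions of step 9 with 15 give 22.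

**Further compounds**

F1 | step 5 | (4aR,8aS)-1-hydroxy-1-isopropenyl-2-methoxy-7-methyl-6-[(triisopropylsilyl)oxy]-4a,5,8,8a-tetrahydronaphthalen-4(1H)-one | COC1=CC(=O)[C@@H]2CC(O[Si](C(C)C)(C(C)C)C(C)C)=C(C)C[C@@H]2C1(O)C(C)=C
F2 | step 6 | (4aR,8S,9aS)-8-hydroxy-7-methoxy-2,9,9-trimethyl-3-[(triisopropylsilyl)oxy]-1,4,4a,8,9,9a-hexahydro-5H-benzo[7]annulen-5-one | COC1=CC(=O)[C@@H]2CC(O[Si](C(C)C)(C(C)C)C(C)C)=C(C)C[C@@H]2C(C)(C)[C@@H]1O
F3 | step 6 | (4aR,8S,9aS)-8-hydroxy-2,5,9,9-tetramethyl-3-[(triisopropylsilyl)oxy]-1,4,4a,8,9,9a-hexahydro-7H-benzo[7]annulen-7-one | O=C1C=C(C)[C@@H]2CC(O[Si](C(C)C)(C(C)C)C(C)C)=C(C)C[C@@H]2C(C)(C)[C@@H]1O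
F4 | step 6 | (4aR,9aS)-2,5,9,9-tetramethyl-3-[(triisopropylsilyl)oxy]-1,4,4a,8,9,9a-hexahydro-7H-benzo[7]annulen-7-one | O=C1C=C(C)[C@@H]2CC(O[Si](C(C)C)(C(C)C)C(C)C)=C(C)C[C@@H]2C(C)(C)C1
F5 | step 13 | 7-O-triethylsilyl ether of 14 | CC[Si](CC)(CC)O[C@@H]1C=C(C)[C@@H]2CC(O[Si](C(C)C)(C(C)C)C(C)C)=C(C)C[C@@H]2C(C)(C)[C@H]1O
F6 | step 13 | 7-O-triethylsilyl 8-O-[(2R,3R)-2,3-dimethyloxirane-2-carboxylate] of 14 | CC[Si](CC)(CC)O[C@@H]1C=C(C)[C@@H]2CC(O[Si](C(C)C)(C(C)C)C(C)C)=C(C)C[C@@H]2C(C)(C)[C@H]1OC(=O)[C@]1(C)O[C@@H]1C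
F7 | step 13 | 8-O-[(2R,3R)-2,3-dimethyloxirane-2-carboxylate] of 14 | O[C@@H]1C=C(C)[C@@H]2CC(O[Si](C(C)C)(C(C)C)C(C)C)=C(C)C[C@@H]2C(C)(C)[C@H]1OC(=O)[C@]1(C)O[C@@H]1C
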